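A one-step world has one product, and a recipe there moves the clock and leaves the outcome alone. These flasks are no such world: starting material leaves for target and for self-condensation product side by side.

    starting material ⇌ dormant form (K1 = 0.95, k1 = 0.13 h⁻¹, Ea1 = 94.0 kJ mol⁻¹, ΔH1 = −29.0 kJ mol⁻¹)
    2 starting material → self-condensation product (k2 = 2.4 M⁻¹ h⁻¹, Ea2 = 69.0 kJ mol⁻¹)
    starting material + reagent → target, rate k3*[starting material]^2*[reagent] (k3 = 33 M⁻² h⁻¹, Ea3 = 61.0 kJ mol⁻¹)
    starting material + protic impurity → quenched substrate (k4 = 0.11 M⁻¹ h⁻¹, Ea4 = 68.0 kJ mol⁻¹)
    (constants at 20 °C)

| flask | starting material | reagent | protic impurity | time | remark | temperature |
|---|---|---|---|---|---|---|
| spring | 0.19 M | 1.05 equiv (fed, over 15 h) | 0.0570 M | 20 h | the addition at 0 °C, then warmed to 20 °C; the feed brings no volume worth counting |  |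
| dawn | 0.19 M | 1.05 equiv (in portions, 4, over 15 h) | 0.0570 M | 20 h | first portion at the start, last at 15 h | 20 °C |
| winter | 0.19 M | 1.05 equiv | 0.0570 M | 20 h | everything together at the start at 0 °C, warmed to 20 °C at 15 h |  |
| summer | 0.19 M | 1.05 equiv (fed, over 15 h) | 0.0570 M | 20 h | all else is in the flask from the start; the feed brings no volume worth counting | 20 °C |
| dusk | 0.19 M (fed, over 15 h) | 1.05 equiv | 0.0570 M | 20 h | all else is in the flask from the start; the feed brings no volume worth counting | 20 °C |

- a species is counted by the starting material in it: one self-condensation product counts as two
- for a step with 2 of a species take k times the square, and two of it per event
- all constants are for 20 °C and move with temperature by the activation energies and enthalpies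

- the best flask by share of target in target plus self-condensation product; "all alike" if 1.5 percentage points covers them all (spring / dawn / winter / summer / dusk / all alike)
- share of target in target plus self-condensation product at the end, spring
- share of target in target plus self-condensation product at the end, dawn
- share of target in target plus self-condensation product at the end, winter
- share of target in target plus self-condensation product at the end, summer
- share of target in target plus self-condensation product at the end, dusk

Starting material goes to target at a rate holding its square times the reagent concentration, and to self-condensation product at a rate holding the same square. Their quotient, the split S, is therefore the target constant times the reagent concentration, over twice the self-condensation constant. Starting material cancels from S, and the share of target in what forms at each instant is S over one plus S. With the full reagent charge present at 20 °C, the split is 1.37, the carried quantity, and it scales with the fraction of reagent present.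

The time scales at 20 °C form a ladder. The first half-life of starting material by self-condensation alone is 1.10 h. The relaxation half-life between starting material and dormant form is 2.60 h, longer than that. The feed is longer again, at 15 h, and the half-life of starting material against protic impurity is 111 h, longer still. Because that first half-life is shorter than the feed, summer has received 7.33% of its reagent by then. Its split there is 0.100, and taking that moment to stand for the run, this reckoning of my own puts summer near 9.11%.

Winter holds its whole reagent charge from the start, at 0 °C, and the target step has the lower activation energy, so its split opens at 1.7, a first share of 63.6%. Working with the fraction of reagent left, if that share of the starting material goes to target, the fraction of reagent falls by that share over 1.05 equiv, and the average of the start and end fractions lowers the split to 1.22. By this reckoning of my own, that split gives winter 54.9%.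

The forecast named winter as best, with 55% for winter, 52% for dusk, 44% for dawn, 43% for summer and 41% for spring, holding that “selectivity depends almost only on how much reagent is present”. It differs from the reckoning above on summer.

The flasks ended at 32.3% for spring, 22.6% for dawn, 55.9% for winter, 13.4% for summer and 52.0% for dusk, with winter best. Summer ended with 89.0% of its reagent standing, a split of 1.22, but with 4.84% of the starting material left and 74.9% in self-condensation product. Winter's split opened at 1.7 and stood at 0.75 at 20.0 h, with half of its self-condensation up to that time done by 3.29 h. A neighbour of winter charged with 0.076 M of starting material, at the same equivalents of reagent, opens at a split of 0.698, and the same reagent-left step lowers that to 0.561, a reckoned share of 35.9%; that flask ended at 36.5%.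

The constants are those of an exercise; the run is a simulation.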